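The numbers in the tables were generated by integration with made-up constants; the scatter is artificial.

I had to say which of these flasks ends highest in over-reaction product, and by how much.

all flasks: free catalyst 0.21 mol%

| charge | starting material | reagent | second catalyst | remark | time |
|---|---|---|---|---|---|
| maple | 0.10 M | 1.1 equiv | 0.29 mol% | run made earlier |  |
| elm | 0.10 M | 1.1 equiv | 0.41 mol% | run made earlier |  |
| larch | 0.10 M | 1.1 equiv | 0.64 mol% | run made earlier |  |
| spring | 0.10 M (in portions, 2, over 3.0 h) | 1.10 equiv | 0.29 mol% | first portion at the start, last at 3.0 h | 4.0 h |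
| autumn | 0.10 M | 1.10 equiv | 0.29 mol% | everything together at the start | 4.0 h |
| midnight | 0.10 M (fed, over 3.0 h) | 1.10 equiv | 0.29 mol% | all else is in the flask from the start; the feed brings no volume worth counting | 4.0 h |
| dusk | 0.10 M | 1.10 equiv (fed, over 3.0 h) | 0.29 mol% | all else is in the flask from the start; the feed brings no volume worth counting | 4.0 h |

* the flask that comes out highest in amount of over-reaction product, in percent of the starting material charged; "all alike" if 1.5 percentage points covers them all (spring / autumn / midnight / dusk / all alike)
* amount of over-reaction product at the end, in percent of the starting material charged, spring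
* amount of over-reaction product at the end, in percent of the starting material charged, autumn
* amount of over-reaction product at the end, in percent of the starting material charged, midnight
* amount of over-reaction product at the end, in percent of the starting material charged, dusk

| run | time / h | over-reaction product / % | target / % | starting material / % |
|---|---|---|---|---|
| maple | 0.333 | 1.2 | 1.6 | 75.2 |
| maple | 0.667 | 2.1 | 7.7 | 57.0 |
| maple | 1.00 | 6.4 | 9.0 | 42.8 |
| maple | 1.33 | 10.2 | 12.8 | 32.8 |
| maple | 1.50 | 11.8 | 12.9 | 29.4 |
| maple | 2.00 | 19.3 | 14.6 | 19.2 |
| maple | 2.50 | 23.3 | 16.7 | 12.5 |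
| elm | 0.200 | 0 | 3.1 | 85.9 |
| elm | 0.667 | 4.6 | 7.1 | 56.1 |
| elm | 1.00 | 7.2 | 11.6 | 45.1 |
| elm | 1.50 | 14.1 | 15.5 | 27.7 |
| elm | 2.50 | 29.2 | 18.4 | 12.1 |
| elm | 3.00 | 33.3 | 20.7 | 9.3 |
| elm | 4.00 | 37.9 | 19.6 | 3.9 |
| larch | 0.500 | 3.7 | 6.2 | 66.5 |
| larch | 1.00 | 10.7 | 17.3 | 43.3 |
| larch | 1.50 | 18.2 | 18.7 | 29.1 |
| larch | 2.50 | 30.1 | 23.0 | 13.1 |
| larch | 3.00 | 34.3 | 25.2 | 7.6 |
| larch | 4.00 | 37.5 | 24.8 | 3.2 |

(standard deviation of a reading: 1 percentage point)



I began with the starting material. In maple, c(starting material) fell to 19.2 % at 2.00 h, which means a lifetime of 1.21 h. Larch, with more second catalyst, gave 1.22 h, so the decay looked pseudo-first-order. My doubt was the reagent, whose amount I expected to fall during a run. But that lifetime predicts 3.67 % left at 4.0 h, and elm read 3.9 %. So each portion of starting material seemed to run on its own clock.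

In spring and midnight the average entry falls at 1.50 h, which leaves 2.50 h in the flask. I called this the mean age, the time the average portion of starting material has spent in the flask at the end. Autumn's is 4.0 h. Maple read 23.3 % of over-reaction product at 2.50 h, so I put spring and midnight there.

But a mean hides the spread, and the curve bends. Spring's portions are 4.0 h and 1.00 h old. Maple read 6.4 % at 1.00 h, but its last reading was at 2.50 h, so elm's 37.9 % at 4.00 h, taken with more second catalyst, stood in for the older portion. Their mean is 22.1 %, which is 1.2 percentage points under my first figure for spring, against a scatter of 1 point on a reading.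

Autumn has maple's charges carried on to 4.0 h, so I placed it near elm's 37.9 % but under it, since maple read less than elm at 2.50 h, 23.3 % against 29.2 %. Dusk defeated me: its starting material is 4.0 h old, its reagent 2.50 h on average. I guessed midway, 30.6 %.

The forecast named autumn, with 30 % for spring, 34 % for autumn, 27 % for midnight and 30 % for dusk. Of dusk it wrote: “reagent is starved early”. We agreed on the top flask, but its midnight stood higher than my figure.

The flasks gave autumn highest at 35.9 %, then dusk 29.6 %, spring 26.4 % and midnight 25.1 %.

reagent + second catalyst + intermediate → second catalyst + target (k = 5.50 M⁻² s⁻¹); starting material + free catalyst → free catalyst + intermediate (k = 1.10 M⁻¹ s⁻¹); reagent + free catalyst + target → free catalyst + over-reaction product (k = 19.0 M⁻² s⁻¹) Autumn ended with 43.4 % of the starting material charged standing as intermediate, a species the readings do not list. Spring and midnight, sharing the mean age of 2.50 h, ended 1.3 points apart against a margin of 1.5 points. Midnight stood 1.8 points above maple's reading at that age, and spring stood 3.1 points above it.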